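## The problem

The target 18, 5,7,8-trimethoxy-2-(2,3,4,5-tetramethoxyphenyl)-4H-chromen-4-one, is a flat, achiral flavone with seven methyl ethers. It has no stereocentre, so no centre can steer another; the centres that appear on the way (C2, later C4) are formed racemic and are erased before the end. The real questions are regiochemistry and oxidation level. Ring A bears oxygen at C5, C7, C8 and C8a and leaves only C6–H, and ring C must be fused to it through a C–C bond at C4a, a carbon lying between O1 and the 5-methoxyl. Ring B, a 2,3,4,5-tetramethoxyphenyl group, sits on C2, and C4 must end as a ketone conjugated with a C2=C3 double bond. The aryl methyl ethers (the one at C5 is peri to the carbonyl) do not tolerate AlCl3 or BBr3, and both rings, above all C6–H between two methoxyls, are exposed to electrophilic halogen, mercury salts and one-electron oxidants. The feature that makes the key step possible is that C8 is methoxylated, so C4a is the only unsubstituted carbon ortho to O1, while O1, C2 with ring B, C3 and C4 can be drawn as an aryl 1-arylpropargyl ether. A [3,3] shift of that ether can deliver C4 to C4a and to no other productive position, so the ether oxygen fixes the whole pattern of ring A.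

## Retrosynthesis

The last operations change oxidation level only. The C2=C3 double bond and the C4 carbonyl of 18 are traced back through flavanone 17 to the flavan-4-ol 16. Oxidation of a benzylic alcohol and dehydrogenation of a flavanone are reliable reactions of this class, and one oxidant, IBX, can do both in one flask. No skeletal bond is cut; the gain is that C4 need only be a secondary alcohol. The forward step must leave the electron-rich rings alone, which favours IBX over halogen-based dehydrogenation.

Cutting the C4–O bond of 16 leads to the 2H-chromene 15, whose C3=C4 bond is a styrene-type alkene conjugated with ring A. A shorter endgame, hydride abstraction from C2 of 15 with DDQ and capture by water, was weighed and set aside: after loss of hydride, water is expected to attack C2 and not C4, and ring C would open with the carbonyl on the ring B side. Hydroboration would place oxygen on C3, and Hg(OAc)2 or bromonium reagents would have to choose between the alkene and C6–H. Hydrogen-atom transfer from a cobalt hydride should give the benzylic C4 radical selectively, and oxygen follows (Mukaiyama hydration). The forward reaction is asked only for Markovnikov regiochemistry; the configuration at C4 does not matter.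

The ring-forming disconnection cuts C4–C4a of 15 and, formally, O1–C2, which is broken and re-made in the same step; the precursor is the aryl propargyl ether 11. The neighbouring cuts (acylation of ring A at C4a, or aldol condensation at C2–C3) both need a C-acylation ortho to the ring A hydroxyl. That calls for Lewis acids that cleave ortho-methoxyls and has to choose between the ortho and para positions. The sigmatropic cut needs no reagent and takes its regiochemistry from the substrate, because the second ortho position is blocked. 11 is an open-chain ether of two monocyclic halves of similar size, so the route becomes convergent. The forward step must reach the [3,3] shift before the doubly activated C–O bond ionises.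

Cutting O1–C2 divides 11 into 2,3,5-trimethoxyphenol (5) and the propargylic alcohol 10. A Mitsunobu etherification is preferred to alkylation of the phenoxide with a propargylic halide, since a 1-arylpropargyl halide with ortho- and para-methoxyls would be too labile to handle; here the alcohol is activated only in the flask. 10 is racemic, so nothing is asked of configuration; what is asked is O-alkylation rather than C-alkylation of a very electron-rich phenol.

C2–C3 of 10 is cut to 2,3,4,5-tetramethoxybenzaldehyde (8) and ethynylmagnesium bromide (9), a plain carbonyl addition. The C1'–C2 bond of 8 is then cut to 1,2,3,4-tetramethoxybenzene (6). Its two free positions are equivalent, so a Vilsmeier–Haack formylation (through iminium salt 7) can give only one aldehyde. Ring B thus costs two steps from a commercial arene.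

Phenol 5 has its hydroxyl at the end of a row of three oxygens with a fourth oxygen meta to it, a pattern that neither partial methylation nor electrophilic substitution of a simpler phenol gives cleanly. Its C–O bond is therefore taken back to the C–Br bond of 1-bromo-2,3,5-trimethoxybenzene (4). The 5-methoxyl of 4 goes back to the hydroxyl of 3-bromo-4,5-dimethoxyphenol (3), and that hydroxyl to the formyl group of commercial 3-bromo-4,5-dimethoxybenzaldehyde (1) by Baeyer–Villiger oxidation through formate 2. Every oxygen is placed by the starting material, and no selectivity has to be won.

## Roads not taken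

Alternative 1: Isoxazole as a masked 1,3-diketone.
- Cut: through ring C at C3–C4 and O–C2 of a latent diketone, stored as an isoxazole.
- Forward key step: PhI(OAc)2 would oxidise the ring A aldoxime A1 to nitrile oxide A2, which adds to the ring B alkyne A3 to give the 3,5-diarylisoxazole A4.
- Merits: the halves are joined by a cycloaddition whose regiochemistry with a terminal alkyne is dependable. C4 arrives at the ketone oxidation level, so no late oxidation is needed. Nothing is heated, and the di-ortho-substituted A2 is shielded against dimerisation.
- Weak points: A1 needs phenol 5 anyway, then ortho-formylation (in competition with the free para position), benzylation and oximation. A3 needs a one-carbon homologation of aldehyde 8. The crowded A2 should add slowly, and PhI(OAc)2 is an oxidant in the presence of a tetraoxygenated ring. Three operations still follow A4: reductive opening of the N–O bond, debenzylation, and acid-induced closure of ring C with loss of ammonia.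
- Comparison: on oxidation level this road is better, since the chosen plan spends steps 8 and 9 on C4 and C2=C3. The chosen plan sets against this a protecting-group-free sequence of nine steps, against about twelve to thirteen, in which ring A never has to be formylated.

Alternative 2: Ring B grown from a squarate.
- Cut: inside ring B; the benzene ring is grown from a four-membered ring.
- Forward key step: the lithium acetylide of 3,3-diethoxypropyne A6 would add to dimethyl squarate A5 to give the 4-alkynyl-4-hydroxycyclobutenone A7. Heating A7 in xylene (Moore rearrangement) would open the four-membered ring and close the six-membered quinone A8.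
- Merits: the four oxygens and the one-carbon handle of ring B are placed without any aromatic substitution. The two quinone oxygens are born different from the two squarate methoxyls, which would matter if ring B carried unlike ether groups.
- Weak points: reduction, double methylation and acetal hydrolysis of A8 lead only to aldehyde 8, which step 4 gives in one operation from commercial 6. All four ethers of the target are methyl, so the built-in differentiation buys nothing. The road does not address ring C or the regiochemistry of ring A, which are the real problems.
- Comparison: this road is better only in generality. For 18 it is about four steps longer to the same aldehyde and would still need the chosen key step or an equivalent.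

Alternative 3: Ring A by polyketide-type Claisen closure on a pyranone.
- Cut: through ring A at C4a–C5; ring C exists first as a 4-pyranone.
- Forward key step: Mg(OMe)2 in methanol would deprotonate the pyranone keto ester A9 so that C4a attacks the ester carbonyl. Loss of methanol and enolisation give the 5,7-dihydroxyflavone A10, and double O-methylation would give 18.
- Merits: ring C is at the flavone oxidation level from the start. The pattern of ring A is written into the chain, with the 8-methoxyl distinguished from the 5- and 7-hydroxyls. No ring A phenol has to be made, and A10 is a branching point for analogues.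
- Weak points: A9 is much harder to assemble than anything in the chosen route. It demands a side-chain C-acylation next to the pyranone ring in competition with O-acylation and self-condensation. In the closure, attack through C4a competes with addition of methoxide to the pyranone ring and with aldol closure from C6 onto the C4 carbonyl. The chelated 5-hydroxyl methylates sluggishly.
- Comparison: after its key step this road is shorter and needs no redox chemistry, which is a real advantage. The chosen plan sets against it fragments reached in two and three standard steps and a key step whose regiochemistry cannot go astray; here the uncertainty lies in making A9.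

Key step: step 7

Assumption: compounds 10, 11, 15 and 17 are racemic and 16 is a mixture of racemic diastereomers; this is immaterial, since every stereocentre is removed before the achiral target 18.

## Route

Step 1
Reactants: 1 3-bromo-4,5-dimethoxybenzaldehyde
Product: 3 3-bromo-4,5-dimethoxyphenol, via 3-bromo-4,5-dimethoxyphenyl formate 2 (not isolated)
Conditions: mCPBA, CH2Cl2, 0 °C to rt; then K2CO3 (cat.), MeOH, rt
Reagents that add atoms: 3-chloroperoxybenzoic acid (mCPBA), OOC(=O)c1cccc(Cl)c1
Why: Baeyer–Villiger oxidation; the aryl group, made electron-rich by the para-methoxyl, migrates in preference to hydrogen, and formate 2 is cleaved by methanolysis without touching the C–Br bond or the ethers.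

Step 2
Reactants: 3 3-bromo-4,5-dimethoxyphenol
Product: 4 1-bromo-2,3,5-trimethoxybenzene
Conditions: MeI, K2CO3, acetone, reflux
Reagents that add atoms: iodomethane, CI
Why: Williamson ether synthesis; the phenoxide is the only nucleophile present and O-methylation of such phenols is routine.

Step 3
Reactants: 4 1-bromo-2,3,5-trimethoxybenzene
Product: 5 2,3,5-trimethoxyphenol
Conditions: Pd2(dba)3 (cat.), tBuXPhos (cat.), KOH, 1,4-dioxane/H2O, 100 °C
Reagents that add atoms: potassium hydroxide, [K+].[OH-]
Why: Pd-catalysed hydroxylation of an aryl bromide (C–O cross-coupling); zerovalent palladium inserts into the C–Br bond, hydroxide replaces bromide, and the bulky biaryl phosphine promotes C–O reductive elimination while keeping the phenoxide formed from coupling again. The hydroxyl enters exactly where bromine stood, so the oxygen pattern of ring A is fixed.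

Step 4
Reactants: 6 1,2,3,4-tetramethoxybenzene
Product: 8 2,3,4,5-tetramethoxybenzaldehyde, via N,N-dimethyl-1-(2,3,4,5-tetramethoxyphenyl)methaniminium dichlorophosphate 7 (not isolated)
Conditions: POCl3, DMF, 0 to 80 °C; then H2O
Reagents that add atoms: N,N-dimethylformamide, CN(C)C=O; water, O
Why: Vilsmeier–Haack formylation; the two free positions of 6 are equivalent and each is ortho and para to a methoxyl, so only one aldehyde can form, and the deactivating iminium group of 7 prevents a second substitution. No Lewis acid strong enough to cleave a methyl ether is present.

Step 5
Reactants: 8 2,3,4,5-tetramethoxybenzaldehyde; 9 ethynylmagnesium bromide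
Product: 10 rac-1-(2,3,4,5-tetramethoxyphenyl)prop-2-yn-1-ol
Conditions: THF, 0 °C to rt; then H2O
Reagents that add atoms: none
Why: Grignard addition of an acetylide to an aldehyde; the carbinol centre (the later C2) is formed racemic and no control is sought.

Step 6
Reactants: 5 2,3,5-trimethoxyphenol; 10 rac-1-(2,3,4,5-tetramethoxyphenyl)prop-2-yn-1-ol
Product: 11 rac-1,2,3,4-tetramethoxy-5-[1-(2,3,5-trimethoxyphenoxy)prop-2-yn-1-yl]benzene
Conditions: PPh3, DIAD, THF, 0 °C to rt
Reagents that add atoms: none
Why: Mitsunobu etherification of a phenol with a secondary propargylic alcohol; the phenol is acidic enough to protonate the betaine and the phenoxide displaces the activated oxygen at the propargylic carbon. The terminal alkyne is inert, and inversion is irrelevant for a racemate.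

Step 7
Reactants: 11 rac-1,2,3,4-tetramethoxy-5-[1-(2,3,5-trimethoxyphenoxy)prop-2-yn-1-yl]benzene
Product: 15 rac-5,7,8-trimethoxy-2-(2,3,4,5-tetramethoxyphenyl)-2H-chromene, via allenyl cyclohexadienone 12 (not isolated), via ortho-allenylphenol 13 (not isolated), via ortho-quinone methide 14 (not isolated)
Conditions: PhNEt2 (degassed), 160–170 °C, argon
Reagents that add atoms: none
Why: This is the aromatic propargyl Claisen rearrangement, whose closest known relatives are the thermal conversions of aryl 1,1-dimethylpropargyl and 1,1-diarylpropargyl ethers into 2,2-disubstituted 2H-chromenes. A [3,3] shift joins the alkyne terminus to the free ortho carbon of ring A (C4–C4a) while O1–C2 breaks, giving allenyl dienone 12, which enolises to phenol 13. A 1,5-hydrogen shift from O–H to the central allene carbon then gives ortho-quinone methide 14 with the vinyl group syn to the carbonyl oxygen. Ring C, the only ring formed, closes by a thermal disrotatory oxa-6π electrocyclisation of 14 that re-forms O1–C2 and restores the aromaticity of ring A. The new stereocentre C2 arises without any controlling element, so 15 is racemic; this is accepted because C2 becomes sp2 in step 9. The step needs regioselectivity for C4a over C8 and over the para carbon C6: a shift to the methoxyl-bearing C8 gives a dienone that cannot enolise and should revert faster than it moves on to C6, whereas the C4a path is drained irreversibly by tautomerisation. The benzylic O1–C2 bond and the electron-rich C4a (ortho to O1 and the 5-methoxyl, para to the 7-methoxyl) should lower the barrier, and the basic solvent keeps 11 and 15 from acid-induced ionisation.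

Step 8
Reactants: 15 rac-5,7,8-trimethoxy-2-(2,3,4,5-tetramethoxyphenyl)-2H-chromene
Product: 16 5,7,8-trimethoxy-2-(2,3,4,5-tetramethoxyphenyl)chroman-4-ol (2,4-cis and 2,4-trans racemates, used as the mixture)
Conditions: Co(acac)2 (cat.), PhSiH3, O2 (1 atm), iPrOH/THF, rt
Reagents that add atoms: dioxygen, O=O
Why: Mukaiyama hydration; a cobalt hydride formed from Co(acac)2, PhSiH3 and O2 transfers a hydrogen atom to C3, the benzylic C4 radical is trapped by O2 and the peroxide is reduced by the silane, so oxygen arrives at C4 in the Markovnikov sense while the radical conditions leave C6–H alone. C4 forms as both epimers and no control is sought, since C2 and C4 are both flattened in step 9; any 17 formed alongside is carried forward.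

Step 9
Reactants: 16 5,7,8-trimethoxy-2-(2,3,4,5-tetramethoxyphenyl)chroman-4-ol
Product: 18 5,7,8-trimethoxy-2-(2,3,4,5-tetramethoxyphenyl)-4H-chromen-4-one, via rac-5,7,8-trimethoxy-2-(2,3,4,5-tetramethoxyphenyl)chroman-4-one 17 (not isolated)
Conditions: IBX, DMSO, rt, then 80 °C
Reagents that add atoms: none
Why: IBX oxidation of the benzylic alcohol to flavanone 17 at room temperature, then IBX-mediated dehydrogenation of the ketone through its enol on warming; the product enone is the vinylogous ester of a flavone, which drives the second stage. Aryl methyl ethers are not attacked by IBX, and both stereocentres disappear.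

## Compound list

1 | 3-bromo-4,5-dimethoxybenzaldehyde | COc1cc(C=O)cc(Br)c1OC | starting material
2 | 3-bromo-4,5-dimethoxyphenyl formate | COc1cc(OC=O)cc(Br)c1OC | intermediate (not isolated)
3 | 3-bromo-4,5-dimethoxyphenol | COc1cc(O)cc(Br)c1OC | intermediate
4 | 1-bromo-2,3,5-trimethoxybenzene | COc1cc(OC)cc(Br)c1OC | intermediate
5 | 2,3,5-trimethoxyphenol | COc1cc(OC)cc(O)c1OC | intermediate
6 | 1,2,3,4-tetramethoxybenzene | COc1ccc(OC)c(OC)c1OC | starting material
7 | N,N-dimethyl-1-(2,3,4,5-tetramethoxyphenyl)methaniminium dichlorophosphate | COc1cc(C=[N+](C)C)c(OC)c(OC)c1OC.[O-]P(=O)(Cl)Cl | intermediate (not isolated)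
8 | 2,3,4,5-tetramethoxybenzaldehyde | COc1cc(C=O)c(OC)c(OC)c1OC | intermediate
9 | ethynylmagnesium bromide | C#C[Mg]Br | starting material
10 | rac-1-(2,3,4,5-tetramethoxyphenyl)prop-2-yn-1-ol | C#CC(O)c1cc(OC)c(OC)c(OC)c1OC | intermediate
11 | rac-1,2,3,4-tetramethoxy-5-[1-(2,3,5-trimethoxyphenoxy)prop-2-yn-1-yl]benzene | C#CC(Oc1cc(OC)cc(OC)c1OC)c1cc(OC)c(OC)c(OC)c1OC | intermediate
12 | 2,3,5-trimethoxy-6-[3-(2,3,4,5-tetramethoxyphenyl)propa-1,2-dien-1-yl]cyclohexa-2,4-dien-1-one (mixture of stereoisomers) | O=C1C(OC)=C(OC)C=C(OC)C1C=C=Cc1cc(OC)c(OC)c(OC)c1OC | intermediate (not isolated)
13 | rac-2,3,5-trimethoxy-6-[3-(2,3,4,5-tetramethoxyphenyl)propa-1,2-dien-1-yl]phenol | Oc1c(OC)c(OC)cc(OC)c1C=C=Cc1cc(OC)c(OC)c(OC)c1OC | intermediate (not isolated)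
14 | (6Z)-2,3,5-trimethoxy-6-[3-(2,3,4,5-tetramethoxyphenyl)prop-2-en-1-ylidene]cyclohexa-2,4-dien-1-one (side-chain alkene geometry not defined) | O=C1C(OC)=C(OC)C=C(OC)/C1=C/C=Cc1cc(OC)c(OC)c(OC)c1OC | intermediate (not isolated)
15 | rac-5,7,8-trimethoxy-2-(2,3,4,5-tetramethoxyphenyl)-2H-chromene | COc1cc(OC)c2c(c1OC)OC(c1cc(OC)c(OC)c(OC)c1OC)C=C2 | intermediate
16 | 5,7,8-trimethoxy-2-(2,3,4,5-tetramethoxyphenyl)chroman-4-ol (2,4-cis and 2,4-trans, each racemic) | COc1cc(OC)c2c(c1OC)OC(c1cc(OC)c(OC)c(OC)c1OC)CC2O | intermediate
17 | rac-5,7,8-trimethoxy-2-(2,3,4,5-tetramethoxyphenyl)chroman-4-one | COc1cc(OC)c2c(c1OC)OC(c1cc(OC)c(OC)c(OC)c1OC)CC2=O | intermediate (not isolated)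
18 | 5,7,8-trimethoxy-2-(2,3,4,5-tetramethoxyphenyl)-4H-chromen-4-one | COc1cc(-c2cc(=O)c3c(OC)cc(OC)c(OC)c3o2)c(OC)c(OC)c1OC | target

## Step count and risks

Total step count: 9. Longest linear sequence: 7 steps (steps 1, 2, 3, 6, 7, 8, 9 from 1); the ring B branch (steps 4 and 5) joins at step 6.

Steps least certain to work:

Step 7 (key step). What may go wrong: heterolysis of the doubly activated benzylic, propargylic C–O bond may outrun the concerted shift, so that the fragments recombine at other ring carbons or at the alkyne terminus. A shift to the methoxyl-bearing ortho carbon followed by a Cope shift may divert material to the para position. The product may also be lost at the reaction temperature through its reversible ring opening and oligomerisation. If a change of conditions (π-acid catalysis with Ph3PAuNTf2 at room temperature) does not help, the approach is changed. Fallback: the same ring is closed from the aldehyde oxidation level, without any ether. Aldehyde 8 is extended by a Wittig reaction with (triphenylphosphoranylidene)acetaldehyde to (E)-3-(2,3,4,5-tetramethoxyphenyl)prop-2-enal F1. F1 is condensed with phenol 5 and PhB(OH)2 in toluene containing propionic acid at reflux with removal of water. The boron atom ties the phenol oxygen to the aldehyde, the free ortho carbon attacks the aldehyde carbon, and the cyclic boronate rac-5,7,8-trimethoxy-2-phenyl-4-[(E)-2-(2,3,4,5-tetramethoxyphenyl)ethenyl]-4H-1,3,2-benzodioxaborine F2 results. On heating, F2 fragments to the same ortho-quinone methide 14, which closes to 15. The fallback sets out from 5 and 8 and returns to the route at 15.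

Step 6. What may go wrong: ionisation of the activated alcohol before the phenol attacks, followed by C-alkylation of the electron-rich phenol at its free ortho or para carbon, attack at the alkyne terminus, or alkylation of the reduced azodicarboxylate. Fallback: alcohol 10 is acetylated (Ac2O, pyridine) to rac-1-(2,3,4,5-tetramethoxyphenyl)prop-2-yn-1-yl acetate F3. F3 is coupled with phenol 5 by copper-catalysed propargylic substitution (Cu(MeCN)4BF4, iPr2NEt, MeOH, 0 °C), a reaction of terminal propargylic esters that delivers oxygen nucleophiles to the propargylic carbon. The fallback sets out from 10 and 5 and returns at 11.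

Step 8. What may go wrong: reduction of the C4 radical to the saturated ring instead of capture by oxygen, stalling at partial conversion as the cobalt catalyst is oxidised, and acid-induced loss of water from the product on silica, which would regenerate 15. Fallback: oxygen is brought to C4 by an ionic route. 15 is treated with NBS in aqueous DMSO at 0 °C to give the bromohydrin rac-3-bromo-5,7,8-trimethoxy-2-(2,3,4,5-tetramethoxyphenyl)chroman-4-ol F4 (water enters at the benzylic C4; the 2,3-trans-3,4-trans isomer is expected to prevail). Dess–Martin periodinane oxidises F4 to rac-3-bromo-5,7,8-trimethoxy-2-(2,3,4,5-tetramethoxyphenyl)chroman-4-one F5, and DBU eliminates HBr from F5 to give 18 directly. The fallback sets out from 15 and returns at 18, so it also replaces step 9. Its own weak point, competing bromination at C6, is why it is not the first choice.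

Step 9. What may go wrong: incomplete dehydrogenation after the fast alcohol oxidation, oxidative damage to the electron-rich rings by hot IBX, or acid-promoted dehydration of 16 before it is oxidised. Fallback: the two changes are separated and the second is done by an iodine-based method. 16 is oxidised with Dess–Martin periodinane in CH2Cl2 to flavanone 17, which is isolated and heated with catalytic I2 in DMSO at 120 °C (iodination at C3, loss of HI, reoxidation of HI by DMSO) to give 18. The fallback sets out from 16, passes through 17 and returns at 18; no new compound is needed (F0).

## Further compounds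

F1 | step 7 | (E)-3-(2,3,4,5-tetramethoxyphenyl)prop-2-enal | O=C/C=C/c1cc(OC)c(OC)c(OC)c1OC
F2 | step 7 | rac-5,7,8-trimethoxy-2-phenyl-4-[(E)-2-(2,3,4,5-tetramethoxyphenyl)ethenyl]-4H-1,3,2-benzodioxaborine | COc1cc(OC)c2c(c1OC)OB(c1ccccc1)OC2/C=C/c1cc(OC)c(OC)c(OC)c1OC
F3 | step 6 | rac-1-(2,3,4,5-tetramethoxyphenyl)prop-2-yn-1-yl acetate | CC(=O)OC(C#C)c1cc(OC)c(OC)c(OC)c1OC
F4 | step 8 | rac-(2,3-trans,3,4-trans)-3-bromo-5,7,8-trimethoxy-2-(2,3,4,5-tetramethoxyphenyl)chroman-4-ol (one enantiomer drawn) | COc1cc(OC)c2c(c1OC)O[C@H](c1cc(OC)c(OC)c(OC)c1OC)[C@@H](Br)[C@@H]2O
F5 | step 8 | rac-(2,3-trans)-3-bromo-5,7,8-trimethoxy-2-(2,3,4,5-tetramethoxyphenyl)chroman-4-one (one enantiomer drawn) | COc1cc(OC)c2c(c1OC)O[C@H](c1cc(OC)c(OC)c(OC)c1OC)[C@@H](Br)C2=O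
F0 | step 9 | none | none
A1 | alternative 1 | (E)-2-(benzyloxy)-3,4,6-trimethoxybenzaldehyde oxime | COc1cc(OC)c(/C=N/O)c(OCc2ccccc2)c1OC
A2 | alternative 1 | 2-(benzyloxy)-3,4,6-trimethoxybenzonitrile oxide | COc1cc(OC)c(C#[N+][O-])c(OCc2ccccc2)c1OC
A3 | alternative 1 | 1-ethynyl-2,3,4,5-tetramethoxybenzene | C#Cc1cc(OC)c(OC)c(OC)c1OC
A4 | alternative 1 | 3-[2-(benzyloxy)-3,4,6-trimethoxyphenyl]-5-(2,3,4,5-tetramethoxyphenyl)isoxazole | COc1cc(OC)c(-c2cc(-c3cc(OC)c(OC)c(OC)c3OC)on2)c(OCc2ccccc2)c1OC
A5 | alternative 2 | dimethyl squarate (3,4-dimethoxycyclobut-3-ene-1,2-dione) | COC1=C(OC)C(=O)C1=O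
A6 | alternative 2 | 3,3-diethoxyprop-1-yne | CCOC(OCC)C#C
A7 | alternative 2 | rac-4-(3,3-diethoxyprop-1-yn-1-yl)-4-hydroxy-2,3-dimethoxycyclobut-2-en-1-one | CCOC(OCC)C#CC1(O)C(OC)=C(OC)C1=O
A8 | alternative 2 | 2-(diethoxymethyl)-5,6-dimethoxycyclohexa-2,5-diene-1,4-dione | CCOC(OCC)C1=CC(=O)C(OC)=C(OC)C1=O
A9 | alternative 3 | rac-methyl 4-methoxy-3-oxo-4-[4-oxo-6-(2,3,4,5-tetramethoxyphenyl)-4H-pyran-2-yl]butanoate | COC(=O)CC(=O)C(OC)c1cc(=O)cc(-c2cc(OC)c(OC)c(OC)c2OC)o1
A10 | alternative 3 | 5,7-dihydroxy-8-methoxy-2-(2,3,4,5-tetramethoxyphenyl)-4H-chromen-4-one | COc1c(O)cc(O)c2c(=O)cc(-c3cc(OC)c(OC)c(OC)c3OC)oc12
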